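**Assumptions.** Positions use 4,9-friedodrimane numbering: C4 bears the =CH2, C5 and C10 are the ring-fusion carbons, C8 is CHMe, C9 is the quaternary carbon and C11 is the benzylic CH2. Read this way, the target SMILES is (5S,8S,9R,10S): a trans-decalin with 5-Me, 8-Me and 9-Me on the β face and H-10 and C11 on the α face.

## Retrosynthetic overview
1. The C4=CH2 comes from a C4 ketone by a final Wittig reaction. C8–H comes from α-face hydrogenation of a Δ7 alkene, and the same operation frees the phenol.
2. Key step: one Pd cascade (6-exo carbopalladation, then Suzuki capture of the neopentyl-Pd) disconnects C8–C9 and C11–aryl together. It closes ring B, creates quaternary C9 and attaches the arene.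
3. The cascade precursor comes from 2-methylcyclohex-2-enone. A catalytic asymmetric conjugate addition of isopropenyl sets C10, and anti alkylation of the enolate with (Z)-1-bromo-3-iodobut-2-ene sets C5.
4. Ring order: ring A and the arene are purchased, and ring B is the only ring formed (step 6). The route uses no Wieland–Miescher ketone and no enolate benzylation.

## Route

**Step 1**
Reactants: 1, but-2-yn-1-ol
Product: 2, (Z)-3-iodobut-2-en-1-ol
Conditions: Red-Al, THF, 0 °C to rt; EtOAc quench; I2, −78 to 0 °C
Reagents that add atoms: iodine, II
Why: In this hydroalumination–iodination, alkoxide-directed trans-hydroalumination places Al on C3 cis to CH2O through a five-membered aluminate, and iodinolysis with retention gives only the Z vinyl iodide.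

**Step 2**
Reactants: 2
Product: 3, (Z)-1-bromo-3-iodobut-2-ene
Conditions: CBr4, PPh3, CH2Cl2, 0 °C, dark
Reagents that add atoms: carbon tetrabromide, BrC(Br)(Br)Br
Why: The Appel reaction is a neutral SN2 displacement at the primary allylic carbon, so the vinyl iodide and its geometry are untouched.

**Step 3**
Reactants: 4, methyl 4-hydroxy-3-iodobenzoate; 5, benzyl bromide
Product: 6, methyl 4-(benzyloxy)-3-iodobenzoate
Conditions: K2CO3, DMF, 40 °C
Reagents that add atoms: benzyl bromide, BrCc1ccccc1
Why: This Williamson etherification of an acidic phenol installs a benzyl group that is later removed without an extra step, in step 7.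

**Step 4**
Reactants: 6; 7, bis(pinacolato)diboron
Product: 8, methyl 4-(benzyloxy)-3-(4,4,5,5-tetramethyl-1,3,2-dioxaborolan-2-yl)benzoate
Conditions: PdCl2(dppf) (3 mol %), KOAc, 1,4-dioxane, 85 °C
Reagents that add atoms: B2pin2, CC1(C)OB(OC1(C)C)B1OC(C)(C)C(C)(C)O1
Why: Miyaura borylation of an aryl iodide works here because the weak acetate base spares the ester and benzyl ether.

**Step 5**
Reactants: 9, 2-methylcyclohex-2-en-1-one; 10, isopropenylmagnesium bromide; 3
Product: 11, (2S,3S)-2-[(2Z)-3-iodobut-2-en-1-yl]-2-methyl-3-(prop-1-en-2-yl)cyclohexan-1-one. The side chain is trans to the isopropenyl group and the methyl is cis to it.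
Conditions: Cu(OTf)2 (3 mol %), chiral hydroxyalkyl-imidazolinium NHC precursor (4 mol %, antipode chosen to give 3S), 10 (1.2 equiv), Et2O, −30 °C; then 3 (1.5 equiv), DMPU, −30 °C to rt
Reagents that add atoms: isopropenylmagnesium bromide, C=C(C)[Mg]Br; bromide 3, C/C(I)=C/CBr
Why: Proposed new method: the closest known reaction is Cu–NHC-catalysed asymmetric conjugate addition of alkyl Grignards to 2-methylcycloalkenones with in-situ enolate alkylation, and an alkenyl Grignard should follow the same π-complex/Cu(III)/reductive-elimination path (sp2 groups transfer faster), so the ligand sets C10, and the tetrasubstituted Mg enolate, whose isopropenyl group sits pseudo-axial to avoid A1,2 strain with the methyl, is alkylated by the allylic bromide (SN2) on the opposite face, which sets C5.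

**Step 6 (key step)**
Reactants: 11; 8
Product: 12, methyl 4-(benzyloxy)-3-{[(1S,4aS,8aS)-1,2,4a-trimethyl-5-oxo-1,4,4a,5,6,7,8,8a-octahydronaphthalen-1-yl]methyl}benzoate. This is a trans-fused Δ7-octalone with 9-Me β-axial and 9-CH2Ar α-equatorial.
Conditions: Pd(OAc)2 (10 mol %), PPh3 (25 mol %), K3PO4, THF–H2O (10:1), 65 °C; 8 (1.5 equiv) added by syringe pump over 6–8 h
Reagents that add atoms: boronate 8, COC(=O)c1ccc(OCc2ccccc2)c(B2OC(C)(C)C(C)(C)O2)c1
Why: In this domino Heck (6-exo-trig carbopalladation)/Suzuki–Miyaura capture, oxidative addition with retention keeps Pd cis to C6, syn insertion into the isopropenyl group forges C8–C9 and leaves a neopentyl alkyl-Pd with no β-hydrogen that survives until the slowly added boronate transmetalates and gives C11–aryl, and on the diequatorial conformer the CH2–PdLn terminus turns to the open α side while the small methyl takes the β site next to the axial C5 methyl, which sets C9.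

**Step 7**
Reactants: 12
Product: 13, methyl 4-hydroxy-3-{[(1R,2S,4aS,8aS)-1,2,4a-trimethyl-5-oxodecahydronaphthalen-1-yl]methyl}benzoate
Conditions: H2 (4 atm), 10 % Pd/C, EtOAc–EtOH, rt
Reagents that add atoms: none
Why: In this catalytic hydrogenation with simultaneous O-benzyl hydrogenolysis, the β face of the Δ7 alkene is screened by the axial C5 and C9 methyls, so H2 adds syn from the α face to give H-8 α and 8-Me β-equatorial (8S), while the hindered ketone and the ester are inert.

**Step 8**
Reactants: 13; 14, methyltriphenylphosphonium bromide
Product: 15, dictyoceratin C, methyl 4-hydroxy-3-{[(1R,2S,4aS,8aS)-1,2,4a-trimethyl-5-methylidenedecahydronaphthalen-1-yl]methyl}benzoate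
Conditions: 14 (6 equiv), NaHMDS (5.5 equiv), toluene–THF, 0 to 80 °C; aq NH4Cl
Reagents that add atoms: methyltriphenylphosphonium bromide, C[P+](c1ccccc1)(c1ccccc1)c1ccccc1.[Br-]
Why: In this Wittig methylenation the first equivalent of ylide makes the phenoxide, whose para donation deactivates the ester towards ylide acylation, so the excess Ph3P=CH2 attacks only the hindered C4 ketone, whose α-carbons are quaternary C5 and a CH2, and no stereocentre can be scrambled.

## Compound list
1 | but-2-yn-1-ol | CC#CCO | starting material
2 | (Z)-3-iodobut-2-en-1-ol | C/C(I)=C/CO | intermediate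
3 | (Z)-1-bromo-3-iodobut-2-ene | C/C(I)=C/CBr | intermediate
4 | methyl 4-hydroxy-3-iodobenzoate | COC(=O)c1ccc(O)c(I)c1 | starting material
5 | benzyl bromide | BrCc1ccccc1 | starting material
6 | methyl 4-(benzyloxy)-3-iodobenzoate | COC(=O)c1ccc(OCc2ccccc2)c(I)c1 | intermediate
7 | bis(pinacolato)diboron | CC1(C)OB(OC1(C)C)B1OC(C)(C)C(C)(C)O1 | starting material
8 | methyl 4-(benzyloxy)-3-(pinacolatoboryl)benzoate | COC(=O)c1ccc(OCc2ccccc2)c(B2OC(C)(C)C(C)(C)O2)c1 | intermediate
9 | 2-methylcyclohex-2-en-1-one | CC1=CCCCC1=O | starting material
10 | isopropenylmagnesium bromide | C=C(C)[Mg]Br | starting material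
11 | (2S,3S)-2-[(Z)-3-iodobut-2-enyl]-2-methyl-3-isopropenylcyclohexanone | O=C1CCC[C@@H](C(C)=C)[C@]1(C)C/C=C(\I)C | intermediate
12 | Δ7-octalone benzyl ether (5S,9S,10S) | O=C1CCC[C@H]2[C@](C)(Cc3cc(C(=O)OC)ccc3OCc3ccccc3)C(C)=CC[C@]12C | intermediate
13 | keto-phenol (5S,8S,9R,10S) | O=C1CCC[C@H]2[C@](C)(Cc3cc(C(=O)OC)ccc3O)[C@@H](C)CC[C@]12C | intermediate
14 | methyltriphenylphosphonium bromide | C[P+](c1ccccc1)(c1ccccc1)c1ccccc1.[Br-] | starting material
15 | dictyoceratin C | C=C1CCC[C@H]2[C@](C)(Cc3cc(C(=O)OC)ccc3O)[C@@H](C)CC[C@]12C | target

## Summary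
Total steps: 8.
Longest linear sequence: 6 steps (1, 2, 5, 6, 7, 8). This is 4 steps from 2-methylcyclohexenone.

**The three steps most likely to fail**
1. **Step 6.** The risks are direct Suzuki coupling of the vinyl iodide before cyclisation, 3-exo cyclopropanation of the neopentyl-Pd onto the new alkene, and insufficient C9 selectivity.
   - Fallback: close ring B by a radical reaction instead of with Pd.
   - Bring the arene in with the nucleophile, as a (Z)-1-arylprop-1-en-2-yl copper reagent, in the conjugate addition.
   - Alkylate the enolate with 3-bromobutyl iodide.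
   - Run a (TMS)3SiH/AIBN 6-exo cyclisation of the C8 secondary radical onto C9 of the styrene. The benzylic radical is reduced to CH2Ar.
   - The all-equatorial chair transition state sets C8 and C9 together, and step 7 shrinks to a debenzylation.
2. **Step 5.** The risks are low ee or low conversion with an alkenyl Grignard on an α-substituted enone.
   - Fallback: use auxiliary control in place of catalysis, starting from enantiopure 2-(p-tolylsulfinyl)cyclohex-2-enone.
   - The sequence is chelation-controlled isopropenyl addition, α-methylation, reductive desulfinylation to the regiodefined enolate, and trapping with 3.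
3. **Step 7.** The risks are that the trisubstituted alkene next to quaternary C9 is inert or gives a mixture at C8.
   - Fallback: use a radical hydrogen-atom-transfer hydrogenation (Mn(dpm)3, PhSiH3, TBHP, i-PrOH). H• adds to C7, and the tertiary C8 radical is quenched from the α face to give the equatorial methyl.
   - Follow with a separate debenzylation (BCl3, pentamethylbenzene, −78 °C).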